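The synthesis rests on cutting the side chain of ring B at C1''–C2'' and at the methyl on C3''. In one operation, zirconium-catalysed methylalumination of a terminal alkyne and zerovalent-palladium benzylation of the resulting alkenylalane build the E-configured trisubstituted olefin C2''=C3'', which carries its methyl on C3'' and the benzylic C1'' attached to ring B C2. The partners are the (R)-silyl ether of 2-methylhept-1-en-6-yn-3-ol, which brings the C6'' stereocentre, and a ring B C2 benzylic chloride that already contains the MOM-protected dihydrochalcone skeleton, with the ring A carbonyl carbon held as a triethylsilyl-protected carbinol. Selective desilylation, oxidation and acid deprotection complete the target.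

Key step: step 13

Remarks on the chemistry (assumptions and design choices)
- Labels: ring A is the 2,4-dioxygenated ring on the carbonyl. Ring B is the catechol ring (C1 propanone chain, C2 side chain, C3 and C4 oxygens). The side chain is numbered C1''–C8'' from ring B.
- The target SMILES encodes 6''R and 2''E, and the route is planned for this isomer only.
- The ring A carbonyl carbon passes the organoaluminium step as a TES-protected carbinol. A cyclic ketal on this electron-rich aryl ketone could only be installed with acid and a diol, which would strip the aryl MOM acetals, and a free ketone would face Me3Al.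
- This carbinol carbon is not controlled: 16–21 are racemic and 24 and 25 are pairs of epimers. Step 15 turns the carbon into the carbonyl, so this has no consequence.
- The ring B aldehyde is reduced before the fragments are joined, so no aldehyde has to be told apart from another carbonyl later.

Step 1
Reactants: 1 pent-4-ynoic acid
Product: 3 N-methoxy-N-methylpent-4-ynamide, via 1-(pent-4-ynoyl)imidazole 2 (not isolated)
Conditions: CDI (1,1'-carbonyldiimidazole), CH2Cl2, 0 °C to rt; then MeNH(OMe)·HCl, rt
Reagents that add atoms: N,O-dimethylhydroxylamine hydrochloride, CNOC.Cl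
Why: Acyl imidazolide formation and aminolysis is a standard Weinreb amide synthesis to which the terminal alkyne is inert.

Step 2
Reactants: 3 N-methoxy-N-methylpent-4-ynamide; 4 isopropenylmagnesium bromide
Product: 6 2-methylhept-1-en-6-yn-3-one, via bromomagnesium hemiaminal chelate 5 (not isolated)
Conditions: 4 (2.5 equiv), THF, −20 to 0 °C; inverse quench into cold 1 M HCl
Reagents that add atoms: isopropenylmagnesium bromide (compound 4), C=C(C)[Mg]Br
Why: Weinreb ketone synthesis, in which the chelated adduct 5 resists a second addition and collapses only on the acidic quench, which also protonates the released amine so that it cannot add to the enone, while the extra Grignard reagent covers any deprotonation of the alkyne C–H.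

Step 3
Reactants: 6 2-methylhept-1-en-6-yn-3-one
Product: 7 (R)-2-methylhept-1-en-6-yn-3-ol
Conditions: (S)-Me-CBS oxazaborolidine [(S)-1-methyl-3,3-diphenyltetrahydro-1H,3H-pyrrolo[1,2-c][1,3,2]oxazaborole] (15 mol %), catecholborane, toluene, −78 °C; MeOH quench, aq. NaOH wash
Reagents that add atoms: none
Why: Corey–Bakshi–Shibata reduction, in which the α-branched isopropenyl group takes the role of the large substituent and the primary alkyl chain that of the small one, so that the (S)-catalyst should deliver hydride to the face that gives the (R)-carbinol, while catecholborane at −78 °C should leave alkyne and alkene alone.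

Step 4
Reactants: 7 (R)-2-methylhept-1-en-6-yn-3-ol
Product: 8 (R)-tert-butyldimethyl[(2-methylhept-1-en-6-yn-3-yl)oxy]silane
Conditions: TBSCl, imidazole, DMF, rt
Reagents that add atoms: tert-butyldimethylsilyl chloride, CC(C)(C)[Si](C)(C)Cl
Why: Standard O-silylation of a secondary alcohol, which does not touch the stereocentre and removes the acidic O–H before the organoaluminium step.

Step 5
Reactants: 9 2,3-dihydroxybenzaldehyde
Product: 10 2,3-bis(methoxymethoxy)benzaldehyde
Conditions: NaH, MOMCl, DMF, 0 °C to rt
Reagents that add atoms: chloromethyl methyl ether, COCCl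
Why: Williamson-type O-alkylation of both phenoxides, with NaH ensuring that the hydrogen-bonded 2-OH reacts as well.

Step 6
Reactants: 10 2,3-bis(methoxymethoxy)benzaldehyde
Product: 11 6-bromo-2,3-bis(methoxymethoxy)benzaldehyde
Conditions: NBS, DMF, rt, dark
Reagents that add atoms: N-bromosuccinimide, O=C1CCC(=O)N1Br
Why: Electrophilic aromatic bromination should occur para to the 3-alkoxy group (C6), because the 2-alkoxy group is twisted out of conjugation between its two neighbours, a regiochemistry established for 2,3-dialkoxybenzaldehydes, and MOM acetals tolerate NBS in DMF.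

Step 7
Reactants: 11 6-bromo-2,3-bis(methoxymethoxy)benzaldehyde
Product: 12 [6-bromo-2,3-bis(methoxymethoxy)phenyl]methanol
Conditions: NaBH4, MeOH/THF, 0 °C
Reagents that add atoms: none
Why: Borohydride reduction of the aldehyde is chemoselective in the presence of the aryl bromide and the acetals and puts the future C1'' at the alcohol oxidation level before the cross-coupling.

Step 8
Reactants: 13 2,4-dihydroxybenzaldehyde
Product: 14 2,4-bis(methoxymethoxy)benzaldehyde
Conditions: NaH, MOMCl, DMF, 0 °C to rt
Reagents that add atoms: chloromethyl methyl ether, COCCl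
Why: Williamson-type O-alkylation of both phenoxides, the strong base overcoming the hydrogen bond of the 2-OH to the aldehyde.

Step 9
Reactants: 14 2,4-bis(methoxymethoxy)benzaldehyde; 15 vinylmagnesium bromide
Product: 16 1-[2,4-bis(methoxymethoxy)phenyl]prop-2-en-1-ol (racemic)
Conditions: THF, −78 to 0 °C; sat. aq. NH4Cl
Reagents that add atoms: vinylmagnesium bromide (compound 15), C=C[Mg]Br
Why: Grignard 1,2-addition to the aldehyde, for which no stereocontrol is needed because this carbon later becomes the ketone carbonyl.

Step 10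
Reactants: 16 1-[2,4-bis(methoxymethoxy)phenyl]prop-2-en-1-ol
Product: 17 {1-[2,4-bis(methoxymethoxy)phenyl]prop-2-en-1-yl}oxy(triethyl)silane (racemic)
Conditions: TESCl, imidazole, DMF, 0 °C
Reagents that add atoms: chlorotriethylsilane, CC[Si](Cl)(CC)CC
Why: O-silylation caps the ionisation-prone doubly activated carbinol with a group that can later be removed in the presence of the secondary TBS ether.

Step 11
Reactants: 17 {1-[2,4-bis(methoxymethoxy)phenyl]prop-2-en-1-yl}oxy(triethyl)silane; 12 [6-bromo-2,3-bis(methoxymethoxy)phenyl]methanol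
Product: 19 {6-{3-[2,4-bis(methoxymethoxy)phenyl]-3-(triethylsilyloxy)propyl}-2,3-bis(methoxymethoxy)phenyl}methanol (racemic), via B-alkyl-9-BBN adduct 18 (not isolated)
Conditions: 9-BBN (1.05 equiv), THF, 0 °C to rt; then 12, Pd(OAc)2 (3 mol %), SPhos (2-dicyclohexylphosphino-2',6'-dimethoxybiphenyl), 3 M aq. K3PO4, THF, 65 °C
Reagents that add atoms: none
Why: Anti-Markovnikov hydroboration of the terminal olefin followed by B-alkyl Suzuki–Miyaura coupling with the aryl bromide forms the ring B C1–CH2 bond, the bulky biaryl phosphine favouring reductive elimination over β-hydride elimination and the free benzylic alcohol being tolerated.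

Step 12
Reactants: 19 {6-{3-[2,4-bis(methoxymethoxy)phenyl]-3-(triethylsilyloxy)propyl}-2,3-bis(methoxymethoxy)phenyl}methanol
Product: 21 {3-[2-(chloromethyl)-3,4-bis(methoxymethoxy)phenyl]-1-[2,4-bis(methoxymethoxy)phenyl]propoxy}triethylsilane (racemic), via benzylic methanesulfonate 20 (not isolated)
Conditions: MsCl, LiCl, 2,4,6-collidine, DMF, 0 °C
Reagents that add atoms: lithium chloride, [Li+].[Cl-]; methanesulfonyl chloride, CS(=O)(=O)Cl (its chloride joins the same chloride pool)
Why: Mesylation and in situ nucleophilic displacement by chloride under buffered, non-acidic conditions should spare the MOM acetals and the TES ether.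

Step 13
Reactants: 8 (R)-tert-butyldimethyl[(2-methylhept-1-en-6-yn-3-yl)oxy]silane; 22 trimethylaluminium; 21 {3-[2-(chloromethyl)-3,4-bis(methoxymethoxy)phenyl]-1-[2,4-bis(methoxymethoxy)phenyl]propoxy}triethylsilane
Product: 24 triethyl{1-[2,4-bis(methoxymethoxy)phenyl]-3-{2-[(2E,6R)-6-(tert-butyldimethylsilyloxy)-3,7-dimethylocta-2,7-dien-1-yl]-3,4-bis(methoxymethoxy)phenyl}propoxy}silane (two epimers at the propane C1), via (E)-alkenyldimethylalane 23 (not isolated)
Conditions: 8 (1.5 equiv), Me3Al (3 equiv), Cp2ZrCl2 (0.4 equiv), ClCH2CH2Cl, 0 °C to rt; volatiles removed in vacuo; then 21 (1 equiv), Pd(PPh3)4 (5 mol %), THF, rt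
Reagents that add atoms: trimethylaluminium (compound 22), C[Al](C)C
Why: A methylzirconocene species activated by aluminium adds its methyl group and the metal in syn fashion across the C≡C bond of 8 with the metal on the unhindered terminal carbon, and exchange with aluminium gives the (E)-alkenyldimethylalane 23. Zerovalent palladium then inserts into the benzylic C–Cl bond of 21, the alkenyl group passes from aluminium to palladium, and reductive elimination joins C1'' to C2'' with retention of the olefin geometry. The closest known reaction type is zirconium-catalysed methylalumination of terminal alkynes followed by palladium-catalysed alkenyl–benzyl cross-coupling of the alkenylalane, a Negishi-type one-pot sequence known for polyoxygenated benzylic chlorides. No ring is closed and no stereocentre is made, and the (R)-centre from step 3 is remote and untouched. The step needs regio- and syn-selectivity, which the terminal alkyne secures and which together fix the E geometry, and chemoselectivity, which the substrate secures because the 1,1-disubstituted olefin, the silyl ethers and the aryl acetals offer no site for carbometalation and the former carbonyl carbon is a silyl-protected carbinol. Stripping the excess Me3Al and working in THF should keep methyl transfer to the benzylic carbon and Lewis acid attack on the MOM acetals in check.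

Step 14
Reactants: 24 triethyl{1-[2,4-bis(methoxymethoxy)phenyl]-3-{2-[(2E,6R)-6-(tert-butyldimethylsilyloxy)-3,7-dimethylocta-2,7-dien-1-yl]-3,4-bis(methoxymethoxy)phenyl}propoxy}silane
Product: 25 1-[2,4-bis(methoxymethoxy)phenyl]-3-{2-[(2E,6R)-6-(tert-butyldimethylsilyloxy)-3,7-dimethylocta-2,7-dien-1-yl]-3,4-bis(methoxymethoxy)phenyl}propan-1-ol (two epimers at C1)
Conditions: HF·pyridine, pyridine, THF, 0 °C
Reagents that add atoms: none
Why: Buffered fluoride desilylation is selective on steric grounds, the triethylsilyl ether being cleaved far faster than the tert-butyldimethylsilyl ether, and the pyridine buffer protects the acetals and the ionisable benzylic carbinol.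

Step 15
Reactants: 25 1-[2,4-bis(methoxymethoxy)phenyl]-3-{2-[(2E,6R)-6-(tert-butyldimethylsilyloxy)-3,7-dimethylocta-2,7-dien-1-yl]-3,4-bis(methoxymethoxy)phenyl}propan-1-ol
Product: 26 1-[2,4-bis(methoxymethoxy)phenyl]-3-{2-[(2E,6R)-6-(tert-butyldimethylsilyloxy)-3,7-dimethylocta-2,7-dien-1-yl]-3,4-bis(methoxymethoxy)phenyl}propan-1-one
Conditions: Dess–Martin periodinane, NaHCO3, CH2Cl2, 0 °C to rt
Reagents that add atoms: none
Why: Dess–Martin oxidation of the only free hydroxyl gives the aryl ketone and merges both epimers into one compound, while olefins, silyl ether and acetals are inert.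

Step 16
Reactants: 26 1-[2,4-bis(methoxymethoxy)phenyl]-3-{2-[(2E,6R)-6-(tert-butyldimethylsilyloxy)-3,7-dimethylocta-2,7-dien-1-yl]-3,4-bis(methoxymethoxy)phenyl}propan-1-one
Product: 27 1-(2,4-dihydroxyphenyl)-3-{3,4-dihydroxy-2-[(2E,6R)-6-hydroxy-3,7-dimethylocta-2,7-dien-1-yl]phenyl}propan-1-one (target)
Conditions: 3 M aq. HCl, MeOH, rt to 40 °C, argon
Reagents that add atoms: none
Why: Acid-catalysed acetal exchange with methanol should remove the four aryl MOM groups and the TBS ether in one operation, the low temperature and dilute acid being chosen to avoid addition of the C3 phenol to the C2''=C3'' olefin and solvolysis of the allylic alcohol.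

Compound list
1 | pent-4-ynoic acid | C#CCCC(=O)O | starting material
2 | 1-(pent-4-ynoyl)-1H-imidazole | C#CCCC(=O)n1ccnc1 | intermediate (not isolated)
3 | N-methoxy-N-methylpent-4-ynamide | C#CCCC(=O)N(C)OC | intermediate
4 | isopropenylmagnesium bromide | C=C(C)[Mg]Br | starting material
5 | bromomagnesium 3-[methoxy(methyl)amino]-2-methylhept-1-en-6-yn-3-olate (chelated tetrahedral adduct) | C=C(C)C(CCC#C)(O[Mg]Br)N(C)OC | intermediate (not isolated)
6 | 2-methylhept-1-en-6-yn-3-one | C=C(C)C(=O)CCC#C | intermediate
7 | (R)-2-methylhept-1-en-6-yn-3-ol | C=C(C)[C@H](O)CCC#C | intermediate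
8 | (R)-tert-butyldimethyl[(2-methylhept-1-en-6-yn-3-yl)oxy]silane | C=C(C)[C@H](O[Si](C)(C)C(C)(C)C)CCC#C | intermediate (key-step precursor)
9 | 2,3-dihydroxybenzaldehyde | O=Cc1cccc(O)c1O | starting material
10 | 2,3-bis(methoxymethoxy)benzaldehyde | O=Cc1cccc(OCOC)c1OCOC | intermediate
11 | 6-bromo-2,3-bis(methoxymethoxy)benzaldehyde | O=Cc1c(Br)ccc(OCOC)c1OCOC | intermediate
12 | [6-bromo-2,3-bis(methoxymethoxy)phenyl]methanol | OCc1c(Br)ccc(OCOC)c1OCOC | intermediate
13 | 2,4-dihydroxybenzaldehyde | O=Cc1ccc(O)cc1O | starting material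
14 | 2,4-bis(methoxymethoxy)benzaldehyde | O=Cc1ccc(OCOC)cc1OCOC | intermediate
15 | vinylmagnesium bromide | C=C[Mg]Br | starting material
16 | 1-[2,4-bis(methoxymethoxy)phenyl]prop-2-en-1-ol (racemic) | C=CC(O)c1ccc(OCOC)cc1OCOC | intermediate
17 | {1-[2,4-bis(methoxymethoxy)phenyl]prop-2-en-1-yl}oxy(triethyl)silane (racemic) | C=CC(O[Si](CC)(CC)CC)c1ccc(OCOC)cc1OCOC | intermediate
18 | 9-{3-[2,4-bis(methoxymethoxy)phenyl]-3-(triethylsilyloxy)propyl}-9-borabicyclo[3.3.1]nonane (racemic) | CC[Si](CC)(CC)OC(CCB1C2CCCC1CCC2)c1ccc(OCOC)cc1OCOC | intermediate (not isolated)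
19 | {6-{3-[2,4-bis(methoxymethoxy)phenyl]-3-(triethylsilyloxy)propyl}-2,3-bis(methoxymethoxy)phenyl}methanol (racemic) | OCc1c(CCC(O[Si](CC)(CC)CC)c2ccc(OCOC)cc2OCOC)ccc(OCOC)c1OCOC | intermediate
20 | 6-{3-[2,4-bis(methoxymethoxy)phenyl]-3-(triethylsilyloxy)propyl}-2,3-bis(methoxymethoxy)benzyl methanesulfonate (racemic) | CS(=O)(=O)OCc1c(CCC(O[Si](CC)(CC)CC)c2ccc(OCOC)cc2OCOC)ccc(OCOC)c1OCOC | intermediate (not isolated)
21 | {3-[2-(chloromethyl)-3,4-bis(methoxymethoxy)phenyl]-1-[2,4-bis(methoxymethoxy)phenyl]propoxy}triethylsilane (racemic; ring B C2 benzylic chloride) | ClCc1c(CCC(O[Si](CC)(CC)CC)c2ccc(OCOC)cc2OCOC)ccc(OCOC)c1OCOC | intermediate (key-step precursor)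
22 | trimethylaluminium | C[Al](C)C | starting material
23 | [(1E,5R)-5-(tert-butyldimethylsilyloxy)-2,6-dimethylhepta-1,6-dien-1-yl]dimethylalane | C=C(C)[C@H](O[Si](C)(C)C(C)(C)C)CC/C(C)=C/[Al](C)C | intermediate (not isolated)
24 | triethyl{1-[2,4-bis(methoxymethoxy)phenyl]-3-{2-[(2E,6R)-6-(tert-butyldimethylsilyloxy)-3,7-dimethylocta-2,7-dien-1-yl]-3,4-bis(methoxymethoxy)phenyl}propoxy}silane (two epimers at the propane C1) | C=C(C)[C@H](O[Si](C)(C)C(C)(C)C)CC/C(C)=C/Cc1c(CCC(O[Si](CC)(CC)CC)c2ccc(OCOC)cc2OCOC)ccc(OCOC)c1OCOC | intermediate (key-step product)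
25 | 1-[2,4-bis(methoxymethoxy)phenyl]-3-{2-[(2E,6R)-6-(tert-butyldimethylsilyloxy)-3,7-dimethylocta-2,7-dien-1-yl]-3,4-bis(methoxymethoxy)phenyl}propan-1-ol (two epimers at C1) | C=C(C)[C@H](O[Si](C)(C)C(C)(C)C)CC/C(C)=C/Cc1c(CCC(O)c2ccc(OCOC)cc2OCOC)ccc(OCOC)c1OCOC | intermediate
26 | 1-[2,4-bis(methoxymethoxy)phenyl]-3-{2-[(2E,6R)-6-(tert-butyldimethylsilyloxy)-3,7-dimethylocta-2,7-dien-1-yl]-3,4-bis(methoxymethoxy)phenyl}propan-1-one | C=C(C)[C@H](O[Si](C)(C)C(C)(C)C)CC/C(C)=C/Cc1c(CCC(=O)c2ccc(OCOC)cc2OCOC)ccc(OCOC)c1OCOC | intermediate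
27 | 1-(2,4-dihydroxyphenyl)-3-{3,4-dihydroxy-2-[(2E,6R)-6-hydroxy-3,7-dimethylocta-2,7-dien-1-yl]phenyl}propan-1-one (CNP0325580.1) | C=C(C)[C@H](O)CC/C(C)=C/Cc1c(CCC(=O)c2ccc(O)cc2O)ccc(O)c1O | target

Total step count: 16 steps.
Longest linear sequence: 9 steps (compound 9 through steps 5, 6, 7, 11, 12, 13, 14, 15 and 16 to compound 27; the branch from compound 13 through steps 8, 9 and 10 is equally long).

Steps most likely to fail

1. Step 13. What may go wrong: incomplete or poorly regioselective carbometalation, slow alkenyl transfer that lets methyl transfer or ionisation and homocoupling of the electron-rich benzylic chloride compete, and Lewis acid erosion of the aryl acetals. The fallback separates the two bond formations and reverses the polarity of the coupling. Setting out from 8, methylalumination as in step 13 gives alane 23, which is quenched with iodine (I2, THF, −30 °C) to give (R,E)-tert-butyl[(7-iodo-2,6-dimethylhepta-1,6-dien-3-yl)oxy]dimethylsilane F1. Setting out from 21, zinc dust and LiCl in THF at rt insert into the C–Cl bond to give the benzylic zinc chloride {6-{3-[2,4-bis(methoxymethoxy)phenyl]-3-(triethylsilyloxy)propyl}-2,3-bis(methoxymethoxy)benzyl}zinc chloride F2. Negishi coupling of F1 with F2 (Pd(OAc)2, SPhos, THF, rt) comes back to the route at 24.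

2. Step 16. What may go wrong: acid-promoted addition of the C3 phenol to the C2''=C3'' olefin (chroman formation), solvolysis or transposition of the allylic alcohol, or incomplete acetal cleavage. The fallback unmasks the phenols without Brønsted acid. Setting out from 26, TMSOTf and 2,2'-bipyridyl in CH2Cl2 at 0 °C should convert the four aryl MOM ethers into the tetrakis(trimethylsilyl) aryl ether of the TBS-protected target F3. Water on work-up hydrolyses it to 1-(2,4-dihydroxyphenyl)-3-{2-[(2E,6R)-6-(tert-butyldimethylsilyloxy)-3,7-dimethylocta-2,7-dien-1-yl]-3,4-dihydroxyphenyl}propan-1-one F4. HF·pyridine in THF at 0 °C to rt then removes the TBS group and comes back to the route at 27.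

3. Step 3. What may go wrong: insufficient facial discrimination between the isopropenyl and the alkyl substituent, or competing conjugate reduction or hydroboration.

Further compounds
F1 | step 13 | (R,E)-tert-butyl[(7-iodo-2,6-dimethylhepta-1,6-dien-3-yl)oxy]dimethylsilane | C=C(C)[C@H](O[Si](C)(C)C(C)(C)C)CC/C(C)=C/I
F2 | step 13 | {6-{3-[2,4-bis(methoxymethoxy)phenyl]-3-(triethylsilyloxy)propyl}-2,3-bis(methoxymethoxy)benzyl}zinc chloride (racemic) | Cl[Zn]Cc1c(CCC(O[Si](CC)(CC)CC)c2ccc(OCOC)cc2OCOC)ccc(OCOC)c1OCOC
F3 | step 16 | tetrakis(trimethylsilyl) aryl ether of the TBS-protected target (not isolated) | C=C(C)[C@H](O[Si](C)(C)C(C)(C)C)CC/C(C)=C/Cc1c(CCC(=O)c2ccc(O[Si](C)(C)C)cc2O[Si](C)(C)C)ccc(O[Si](C)(C)C)c1O[Si](C)(C)C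
F4 | step 16 | 1-(2,4-dihydroxyphenyl)-3-{2-[(2E,6R)-6-(tert-butyldimethylsilyloxy)-3,7-dimethylocta-2,7-dien-1-yl]-3,4-dihydroxyphenyl}propan-1-one | C=C(C)[C@H](O[Si](C)(C)C(C)(C)C)CC/C(C)=C/Cc1c(CCC(=O)c2ccc(O)cc2O)ccc(O)c1O
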